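**Retrosynthetic overview**
- The C9–C10 bond, the ten-membered ring and the C9 carbinol come from one electrochemical Cr/Ni Nozaki–Hiyama–Kishi (NHK) ring closure of an (E)-alkenyl iodide onto an aldehyde; the three acyl groups go on afterwards.
- The trans-4,5-epoxide is set before ring closure: the C9 acid iodolactonises onto the C4=C5 alkene (1,3-induction from C7), and the lactol then closes the oxirane and releases the C9 aldehyde.
- The (Z)-C4=C5 alkene comes from a Still–Gennari olefination of a carvone-derived acid–aldehyde with a phosphonate that already carries the alkenyl iodide.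
- Chiral pool: (R)-carvone supplies C7 (its C2 and methyl are excised), and ethyl (S)-3-hydroxybutanoate supplies the hydroxy-ester side chain.
- Ring order: temporary δ-lactone, then oxirane, then cyclodecene.

Assumption: germacrane numbering (C1–C15) is used to locate atoms in all intermediates; the phosphorus-bearing carbon of 7 is racemic, which does not matter because it becomes sp2 in step 12.

**Phosphonate fragment**

Step 1
Reactants: 1 1-methoxy-4-[(prop-2-yn-1-yloxy)methyl]benzene (PMB propargyl ether)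
Product: 2 5-[(4-methoxybenzyl)oxy]pent-3-yn-1-ol
Conditions: n-BuLi, THF–DMPU, −78 °C; oxirane, −78 °C → rt; H2O
Reagents that add atoms: oxirane (C1CO1)
Why: The lithium acetylide opens oxirane by SN2 (epoxide alkynylation) to give the homopropargylic alcohol; no stereocentre is formed.

Step 2
Reactants: 2 5-[(4-methoxybenzyl)oxy]pent-3-yn-1-ol
Product: 4 (E)-4-iodo-5-[(4-methoxybenzyl)oxy]pent-3-en-1-ol, via vinylstannane 3 (not isolated)
Conditions: Bu3SnH, Mo(CO)3(CNt-Bu)3 (2 mol %), hydroquinone, THF, 55 °C; then I2, CH2Cl2, 0 °C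
Reagents that add atoms: iodine (II); tributyltin hydride (CCCC[SnH](CCCC)CCCC, tin stays only in 3)
Why: Mo-catalysed syn-hydrostannation of a propargylic ether puts tin on the carbon next to CH2O, and iododestannylation goes with retention, so iodine ends trans to the chain (E).

Step 3
Reactants: 4 (E)-4-iodo-5-[(4-methoxybenzyl)oxy]pent-3-en-1-ol
Product: 5 1-({[(E)-2,5-diiodopent-2-en-1-yl]oxy}methyl)-4-methoxybenzene
Conditions: I2, PPh3, imidazole, CH2Cl2, 0 °C
Reagents that add atoms: iodine (II)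
Why: Appel-type (Garegg–Samuelsson) iodination converts the primary alcohol into the iodide without touching the alkenyl iodide.

Step 4
Reactants: 5 1-({[(E)-2,5-diiodopent-2-en-1-yl]oxy}methyl)-4-methoxybenzene; 6 methyl 2-[bis(2,2,2-trifluoroethoxy)phosphoryl]acetate
Product: 7 methyl (5E)-2-[bis(2,2,2-trifluoroethoxy)phosphoryl]-6-iodo-7-[(4-methoxybenzyl)oxy]hept-5-enoate
Conditions: NaH, DMF, 0 °C → rt
Reagents that add atoms: none
Why: SN2 C-alkylation of the stabilised phosphonoacetate anion by the primary iodide gives the α-substituted Still–Gennari reagent.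

**Side-chain acid**

Step 5
Reactants: 8 ethyl (S)-3-hydroxybutanoate
Product: 9 ethyl (2S,3S)-3-hydroxy-2-methylbutanoate
Conditions: LDA (2.2 equiv), THF, −50 → −20 °C; MeI, DMPU, −78 → 0 °C
Reagents that add atoms: iodomethane (CI)
Why: Fráter–Seebach alkylation: the chelated dianion is methylated anti to the C3 methyl, giving the anti (2S,3S) ester.

Step 6
Reactants: 9 ethyl (2S,3S)-3-hydroxy-2-methylbutanoate
Product: 10 ethyl (2R,3S)-3-hydroxy-2-methylbutanoate
Conditions: LDA (2.2 equiv), THF, −78 → −20 °C; AcOH, −78 °C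
Reagents that add atoms: none
Why: Kinetic protonation of the re-formed chelated dianion from the same (anti) face puts the C2 methyl on the other side, so C3 controls C2 and gives the syn (2R,3S) ester (expected dr about 6:1, minor isomer removed by chromatography).

Step 7
Reactants: 10 ethyl (2R,3S)-3-hydroxy-2-methylbutanoate
Product: 11 ethyl (2R,3S)-3-[(tert-butyldimethylsilyl)oxy]-2-methylbutanoate
Conditions: TBSCl, imidazole, DMF, rt
Reagents that add atoms: tert-butyldimethylsilyl chloride (CC(C)(C)[Si](C)(C)Cl)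
Why: Standard silylation protects the secondary hydroxyl so the acid cannot self-acylate in step 21.

Step 8
Reactants: 11 ethyl (2R,3S)-3-[(tert-butyldimethylsilyl)oxy]-2-methylbutanoate
Product: 12 (2R,3S)-3-[(tert-butyldimethylsilyl)oxy]-2-methylbutanoic acid
Conditions: LiOH, THF–H2O, 0 °C → rt; then aq HCl
Reagents that add atoms: lithium hydroxide ([Li+].[OH-])
Why: Mild saponification; the β-silyloxy group prevents retro-aldol and the α-centre is not epimerised at 0 °C.

**Main line**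

Step 9
Reactants: 13 (R)-(−)-carvone
Product: 14 (1R,4R,6R)-1-methyl-4-(prop-1-en-2-yl)-7-oxabicyclo[4.1.0]heptan-2-one
Conditions: 30% H2O2, NaOH (cat.), MeOH, 0 °C
Reagents that add atoms: hydrogen peroxide (OO)
Why: Weitz–Scheffer nucleophilic epoxidation touches only the enone and gives the epoxide trans to the isopropenyl group (these two centres are excised in step 11).

Step 10
Reactants: 14 (1R,4R,6R)-1-methyl-4-(prop-1-en-2-yl)-7-oxabicyclo[4.1.0]heptan-2-one
Product: 15 (1R,4R,6R)-4-(3-chloroprop-1-en-2-yl)-1-methyl-7-oxabicyclo[4.1.0]heptan-2-one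
Conditions: Ca(OCl)2, CO2 (dry ice), CH2Cl2–H2O, 0 °C
Reagents that add atoms: calcium hypochlorite ([Ca+2].[O-]Cl.[O-]Cl)
Why: Ene-type allylic chlorination by HOCl at the only remaining C=C installs the future C12 oxygen site, as known for carvone itself.

Step 11
Reactants: 15 (1R,4R,6R)-4-(3-chloroprop-1-en-2-yl)-1-methyl-7-oxabicyclo[4.1.0]heptan-2-one
Product: 16 (R)-3-(3-chloroprop-1-en-2-yl)-5-oxopentanoic acid
Conditions: H5IO6, THF–H2O, 0 °C → rt
Reagents that add atoms: water (O)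
Why: Periodic acid hydrolyses the epoxide and cleaves the glycol (Malaprade), then cleaves the resulting 1,2-diketone, which removes C2 and its methyl as acetic acid and leaves the C7 centre with an aldehyde arm (C5) and an acid arm (C9).

Step 12
Reactants: 16 (R)-3-(3-chloroprop-1-en-2-yl)-5-oxopentanoic acid; 7 methyl (5E)-2-[bis(2,2,2-trifluoroethoxy)phosphoryl]-6-iodo-7-[(4-methoxybenzyl)oxy]hept-5-enoate
Product: 17 (3R,5Z,9E)-3-(3-chloroprop-1-en-2-yl)-10-iodo-6-(methoxycarbonyl)-11-[(4-methoxybenzyl)oxy]undeca-5,9-dienoic acid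
Conditions: KHMDS (2.1 equiv), 18-crown-6, THF, −78 °C
Reagents that add atoms: none
Why: Still–Gennari (Z-selective Horner–Wadsworth–Emmons) olefination of the aldehyde, with the acid held as its potassium salt, places the ester cis to C6, so C3 and C6 are trans as the trans-epoxide needs.

Step 13
Reactants: 17 (3R,5Z,9E)-3-(3-chloroprop-1-en-2-yl)-10-iodo-6-(methoxycarbonyl)-11-[(4-methoxybenzyl)oxy]undeca-5,9-dienoic acid
Product: 18 (3R,5Z,9E)-3-(3-chloroprop-1-en-2-yl)-6-(hydroxymethyl)-10-iodo-11-[(4-methoxybenzyl)oxy]undeca-5,9-dienoic acid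
Conditions: DIBAL-H (3.3 equiv), CH2Cl2, −78 °C; Rochelle salt
Reagents that add atoms: none
Why: DIBAL reduces the enoate 1,2 to the allylic alcohol (C15–OH), while the aluminium carboxylate formed from the acid is inert at −78 °C.

Step 14
Reactants: 18 (3R,5Z,9E)-3-(3-chloroprop-1-en-2-yl)-6-(hydroxymethyl)-10-iodo-11-[(4-methoxybenzyl)oxy]undeca-5,9-dienoic acid
Product: 19 (4R,6R)-4-(3-chloroprop-1-en-2-yl)-6-[(2R,5E)-1-hydroxy-2,6-diiodo-7-[(4-methoxybenzyl)oxy]hept-5-en-2-yl]oxan-2-one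
Conditions: I2, NaHCO3, MeCN–H2O, 0 °C, dark
Reagents that add atoms: iodine (II)
Why: Kinetic iodolactonisation: the iodonium should form on the trisubstituted alkene (the chloromethyl-vinyl group is estimated to be roughly 100-fold less nucleophilic), 6-exo capture through a chair with both substituents equatorial gives the cis-4,6-lactone so C7 sets C5, and anti addition sets C4.

Step 15
Reactants: 19 (4R,6R)-4-(3-chloroprop-1-en-2-yl)-6-[(2R,5E)-1-hydroxy-2,6-diiodo-7-[(4-methoxybenzyl)oxy]hept-5-en-2-yl]oxan-2-one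
Product: 20 (4R,6R)-6-[(2R,5E)-1-[(tert-butyldimethylsilyl)oxy]-2,6-diiodo-7-[(4-methoxybenzyl)oxy]hept-5-en-2-yl]-4-(3-chloroprop-1-en-2-yl)oxan-2-one
Conditions: TBSCl, imidazole, DMF, 0 °C
Reagents that add atoms: tert-butyldimethylsilyl chloride (CC(C)(C)[Si](C)(C)Cl)
Why: Silylation of the primary C15 hydroxyl prevents Payne rearrangement in step 16 and keeps it apart from the C9 hydroxyl later.

Step 16
Reactants: 20 (4R,6R)-6-[(2R,5E)-1-[(tert-butyldimethylsilyl)oxy]-2,6-diiodo-7-[(4-methoxybenzyl)oxy]hept-5-en-2-yl]-4-(3-chloroprop-1-en-2-yl)oxan-2-one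
Product: 22 (3R)-3-{[(2R,3S)-3-{[(tert-butyldimethylsilyl)oxy]methyl}-3-[(E)-4-iodo-5-[(4-methoxybenzyl)oxy]pent-3-en-1-yl]oxiran-2-yl]methyl}-4-(chloromethyl)pent-4-enal, via iodo-lactol 21 (not isolated)
Conditions: DIBAL-H (1.1 equiv), CH2Cl2, −78 °C; then K2CO3, MeOH, 0 °C
Reagents that add atoms: none
Why: Half-reduction gives the lactol, and in base its open hydroxy-aldehyde form displaces the anti-periplanar tertiary iodide (Williamson epoxide closure, inversion at C4), giving the trans-(4S,5R)-epoxide and freeing the C9 aldehyde.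

Step 17
Reactants: 22 (3R)-3-{[(2R,3S)-3-{[(tert-butyldimethylsilyl)oxy]methyl}-3-[(E)-4-iodo-5-[(4-methoxybenzyl)oxy]pent-3-en-1-yl]oxiran-2-yl]methyl}-4-(chloromethyl)pent-4-enal
Product: 23 (3R)-4-(acetoxymethyl)-3-{[(2R,3S)-3-{[(tert-butyldimethylsilyl)oxy]methyl}-3-[(E)-4-iodo-5-[(4-methoxybenzyl)oxy]pent-3-en-1-yl]oxiran-2-yl]methyl}pent-4-enal
Conditions: CsOAc, 18-crown-6 (cat.), DMF, rt
Reagents that add atoms: caesium acetate ([Cs+].CC([O-])=O)
Why: SN2 displacement of the primary allylic chloride by acetate installs the 12-acetate, and removes the allylic halide before chromium is used.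

Step 18
Reactants: 23 (3R)-4-(acetoxymethyl)-3-{[(2R,3S)-3-{[(tert-butyldimethylsilyl)oxy]methyl}-3-[(E)-4-iodo-5-[(4-methoxybenzyl)oxy]pent-3-en-1-yl]oxiran-2-yl]methyl}pent-4-enal
Product: 24 (1(10)E,4S,5R,7S,9S)-12-acetoxy-15-(tert-butyldimethylsilyloxy)-4,5-epoxy-14-(4-methoxybenzyloxy)germacra-1(10),11(13)-dien-9-ol
Conditions: CrCl2 (15 mol %), NiCl2·neocuproine (2 mol %), Cp2ZrCl2 (1.2 equiv), LiCl, DMF, rt; undivided cell, Al(+)/Ni foam(−), constant current; slow addition of 23 (final 2 mM)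
Reagents that add atoms: none
Why: Proposed new method: an electroreductive Cr/Ni-catalysed NHK ring closure to a ten-membered carbocycle — Ni(0) inserts into C10–I with retention, transmetalates to Cr(III), the alkenyl–Cr adds to the C9 aldehyde, Cp2ZrCl2 releases the Cr alkoxide and the cathode regenerates Cr(II)/Ni(0), while A(1,2) strain with the C10 CH2OPMB group is expected to hold the metal alkoxide pseudo-axial, anti to the equatorial C7 side chain (9S, a prediction not a certainty); the closest known chemistry is the intermolecular electrochemical NHK coupling and stoichiometric CrCl2/NiCl2 NHK macrocyclisations, and I am not aware of a catalytic electrochemical medium-ring NHK closure.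

Step 19
Reactants: 24 (1(10)E,4S,5R,7S,9S)-12-acetoxy-15-(tert-butyldimethylsilyloxy)-4,5-epoxy-14-(4-methoxybenzyloxy)germacra-1(10),11(13)-dien-9-ol
Product: 25 (1(10)E,4S,5R,7S,9S)-12-acetoxy-15-(tert-butyldimethylsilyloxy)-4,5-epoxy-14-(4-methoxybenzyloxy)germacra-1(10),11(13)-dien-9-yl 3-methylbutanoate
Conditions: isovaleric anhydride, DMAP, Et3N, CH2Cl2, 0 °C → rt
Reagents that add atoms: 3-methylbutanoic anhydride (CC(C)CC(=O)OC(=O)CC(C)C)
Why: DMAP-catalysed acylation of the only free hydroxyl, with retention at C9.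

Step 20
Reactants: 25 (1(10)E,4S,5R,7S,9S)-12-acetoxy-15-(tert-butyldimethylsilyloxy)-4,5-epoxy-14-(4-methoxybenzyloxy)germacra-1(10),11(13)-dien-9-yl 3-methylbutanoate
Product: 26 (1(10)E,4S,5R,7S,9S)-12-acetoxy-15-(tert-butyldimethylsilyloxy)-4,5-epoxy-14-hydroxygermacra-1(10),11(13)-dien-9-yl 3-methylbutanoate
Conditions: DDQ (1.2 equiv), CH2Cl2–pH 7 buffer, 0 °C
Reagents that add atoms: none
Why: Oxidative PMB cleavage under buffered neutral conditions spares the epoxide, the silyl ether and the three esters.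

Step 21
Reactants: 26 (1(10)E,4S,5R,7S,9S)-12-acetoxy-15-(tert-butyldimethylsilyloxy)-4,5-epoxy-14-hydroxygermacra-1(10),11(13)-dien-9-yl 3-methylbutanoate; 12 (2R,3S)-3-[(tert-butyldimethylsilyl)oxy]-2-methylbutanoic acid
Product: 27 (1(10)E,4S,5R,7S,9S)-12-acetoxy-15-(tert-butyldimethylsilyloxy)-4,5-epoxy-9-(3-methylbutanoyloxy)germacra-1(10),11(13)-dien-14-yl (2R,3S)-3-[(tert-butyldimethylsilyl)oxy]-2-methylbutanoate
Conditions: EDC·HCl, DMAP, CH2Cl2, 0 °C → rt
Reagents that add atoms: none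
Why: Steglich esterification of the primary allylic alcohol attaches the side chain with both of its centres unchanged.

Step 22
Reactants: 27 (1(10)E,4S,5R,7S,9S)-12-acetoxy-15-(tert-butyldimethylsilyloxy)-4,5-epoxy-9-(3-methylbutanoyloxy)germacra-1(10),11(13)-dien-14-yl (2R,3S)-3-[(tert-butyldimethylsilyl)oxy]-2-methylbutanoate
Product: 28 CNP0132467.1 (target)
Conditions: HF·pyridine, pyridine, THF, 0 °C → rt
Reagents that add atoms: none
Why: Buffered fluoride desilylation removes both TBS groups without base, so neither Payne rearrangement nor acyl migration is expected, although HF opening of the trisubstituted epoxide is a possible side reaction to watch.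

**Compound list**
1 | 1-methoxy-4-[(prop-2-yn-1-yloxy)methyl]benzene | C#CCOCc1ccc(OC)cc1 | starting material
2 | 5-[(4-methoxybenzyl)oxy]pent-3-yn-1-ol | OCCC#CCOCc1ccc(OC)cc1 | intermediate
3 | (E)-5-[(4-methoxybenzyl)oxy]-4-(tributylstannyl)pent-3-en-1-ol | OCC/C=C(/[Sn](CCCC)(CCCC)CCCC)COCc1ccc(OC)cc1 | intermediate
4 | (E)-4-iodo-5-[(4-methoxybenzyl)oxy]pent-3-en-1-ol | OCC/C=C(/I)COCc1ccc(OC)cc1 | intermediate
5 | 1-({[(E)-2,5-diiodopent-2-en-1-yl]oxy}methyl)-4-methoxybenzene | ICC/C=C(/I)COCc1ccc(OC)cc1 | intermediate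
6 | methyl 2-[bis(2,2,2-trifluoroethoxy)phosphoryl]acetate | COC(=O)CP(=O)(OCC(F)(F)F)OCC(F)(F)F | starting material
7 | methyl (5E)-2-[bis(2,2,2-trifluoroethoxy)phosphoryl]-6-iodo-7-[(4-methoxybenzyl)oxy]hept-5-enoate (racemic at C2) | COC(=O)C(CC/C=C(/I)COCc1ccc(OC)cc1)P(=O)(OCC(F)(F)F)OCC(F)(F)F | intermediate
8 | ethyl (S)-3-hydroxybutanoate | CCOC(=O)C[C@H](C)O | starting material
9 | ethyl (2S,3S)-3-hydroxy-2-methylbutanoate | CCOC(=O)[C@@H](C)[C@H](C)O | intermediate
10 | ethyl (2R,3S)-3-hydroxy-2-methylbutanoate | CCOC(=O)[C@H](C)[C@H](C)O | intermediate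
11 | ethyl (2R,3S)-3-[(tert-butyldimethylsilyl)oxy]-2-methylbutanoate | CCOC(=O)[C@H](C)[C@H](C)O[Si](C)(C)C(C)(C)C | intermediate
12 | (2R,3S)-3-[(tert-butyldimethylsilyl)oxy]-2-methylbutanoic acid | OC(=O)[C@H](C)[C@H](C)O[Si](C)(C)C(C)(C)C | intermediate
13 | (R)-(−)-carvone | CC1=CC[C@H](CC1=O)C(C)=C | starting material
14 | (1R,4R,6R)-1-methyl-4-(prop-1-en-2-yl)-7-oxabicyclo[4.1.0]heptan-2-one | C[C@@]12O[C@@H]1C[C@H](CC2=O)C(C)=C | intermediate
15 | (1R,4R,6R)-4-(3-chloroprop-1-en-2-yl)-1-methyl-7-oxabicyclo[4.1.0]heptan-2-one | C[C@@]12O[C@@H]1C[C@H](CC2=O)C(=C)CCl | intermediate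
16 | (R)-3-(3-chloroprop-1-en-2-yl)-5-oxopentanoic acid | O=CC[C@H](CC(=O)O)C(=C)CCl | intermediate
17 | (3R,5Z,9E)-3-(3-chloroprop-1-en-2-yl)-10-iodo-6-(methoxycarbonyl)-11-[(4-methoxybenzyl)oxy]undeca-5,9-dienoic acid | OC(=O)C[C@@H](C/C=C(/CC/C=C(/I)COCc1ccc(OC)cc1)C(=O)OC)C(=C)CCl | intermediate
18 | (3R,5Z,9E)-3-(3-chloroprop-1-en-2-yl)-6-(hydroxymethyl)-10-iodo-11-[(4-methoxybenzyl)oxy]undeca-5,9-dienoic acid | OC(=O)C[C@@H](C/C=C(/CC/C=C(/I)COCc1ccc(OC)cc1)CO)C(=C)CCl | intermediate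
19 | (4R,6R)-4-(3-chloroprop-1-en-2-yl)-6-[(2R,5E)-1-hydroxy-2,6-diiodo-7-[(4-methoxybenzyl)oxy]hept-5-en-2-yl]oxan-2-one | O=C1C[C@@H](C[C@@H](O1)[C@](I)(CO)CC/C=C(/I)COCc2ccc(OC)cc2)C(=C)CCl | intermediate
20 | (4R,6R)-6-[(2R,5E)-1-[(tert-butyldimethylsilyl)oxy]-2,6-diiodo-7-[(4-methoxybenzyl)oxy]hept-5-en-2-yl]-4-(3-chloroprop-1-en-2-yl)oxan-2-one | O=C1C[C@@H](C[C@@H](O1)[C@](I)(CO[Si](C)(C)C(C)(C)C)CC/C=C(/I)COCc2ccc(OC)cc2)C(=C)CCl | intermediate
21 | (4R,6R)-6-[(2R,5E)-1-[(tert-butyldimethylsilyl)oxy]-2,6-diiodo-7-[(4-methoxybenzyl)oxy]hept-5-en-2-yl]-4-(3-chloroprop-1-en-2-yl)oxan-2-ol (anomer mixture) | OC1C[C@@H](C[C@@H](O1)[C@](I)(CO[Si](C)(C)C(C)(C)C)CC/C=C(/I)COCc2ccc(OC)cc2)C(=C)CCl | intermediate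
22 | (3R)-3-{[(2R,3S)-3-{[(tert-butyldimethylsilyl)oxy]methyl}-3-[(E)-4-iodo-5-[(4-methoxybenzyl)oxy]pent-3-en-1-yl]oxiran-2-yl]methyl}-4-(chloromethyl)pent-4-enal | O=CC[C@@H](C[C@H]1O[C@]1(CO[Si](C)(C)C(C)(C)C)CC/C=C(/I)COCc2ccc(OC)cc2)C(=C)CCl | intermediate
23 | (3R)-4-(acetoxymethyl)-3-{[(2R,3S)-3-{[(tert-butyldimethylsilyl)oxy]methyl}-3-[(E)-4-iodo-5-[(4-methoxybenzyl)oxy]pent-3-en-1-yl]oxiran-2-yl]methyl}pent-4-enal | O=CC[C@@H](C[C@H]1O[C@]1(CO[Si](C)(C)C(C)(C)C)CC/C=C(/I)COCc2ccc(OC)cc2)C(=C)COC(C)=O | intermediate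
24 | (1(10)E,4S,5R,7S,9S)-12-acetoxy-15-(tert-butyldimethylsilyloxy)-4,5-epoxy-14-(4-methoxybenzyloxy)germacra-1(10),11(13)-dien-9-ol | C=C(COC(C)=O)[C@H]1C[C@H](O)/C(COCc3ccc(OC)cc3)=C/CC[C@@]2(CO[Si](C)(C)C(C)(C)C)O[C@@H]2C1 | intermediate
25 | 9-O-(3-methylbutanoyl) ester of 24 | C=C(COC(C)=O)[C@H]1C[C@H](OC(=O)CC(C)C)/C(COCc3ccc(OC)cc3)=C/CC[C@@]2(CO[Si](C)(C)C(C)(C)C)O[C@@H]2C1 | intermediate
26 | (1(10)E,4S,5R,7S,9S)-12-acetoxy-15-(tert-butyldimethylsilyloxy)-4,5-epoxy-14-hydroxygermacra-1(10),11(13)-dien-9-yl 3-methylbutanoate | C=C(COC(C)=O)[C@H]1C[C@H](OC(=O)CC(C)C)/C(CO)=C/CC[C@@]2(CO[Si](C)(C)C(C)(C)C)O[C@@H]2C1 | intermediate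
27 | 14-O-[(2R,3S)-3-(tert-butyldimethylsilyloxy)-2-methylbutanoyl] ester of 26 | C=C(COC(C)=O)[C@H]1C[C@H](OC(=O)CC(C)C)/C(COC(=O)[C@H](C)[C@H](C)O[Si](C)(C)C(C)(C)C)=C/CC[C@@]2(CO[Si](C)(C)C(C)(C)C)O[C@@H]2C1 | intermediate
28 | CNP0132467.1: (1(10)E,4S,5R,7S,9S)-12-acetoxy-4,5-epoxy-15-hydroxy-9-(3-methylbutanoyloxy)germacra-1(10),11(13)-dien-14-yl (2R,3S)-3-hydroxy-2-methylbutanoate | C=C(COC(C)=O)[C@H]1C[C@H](OC(=O)CC(C)C)/C(COC(=O)[C@H](C)[C@H](C)O)=C/CC[C@@]2(CO)O[C@@H]2C1 | target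

**Totals**
Total steps: 22. Longest linear sequence: 15 (steps 1–4, then 12–22); the carvone branch is 14 steps (9–22).

**Three steps most likely to fail**

Step 18 (the proposed new step). The electro-catalytic turnover may fail at high dilution, or C9 may form with the wrong configuration. The fallback sets out from 23 and uses the known stoichiometric Kishi–Nozaki macrocyclisation (CrCl2 about 8 equiv, NiCl2 1 mol %, DMSO–THF, syringe pump) without any electrochemistry, returning at 24. If that known reaction gives mainly the C9 epimer, (1(10)E,4S,5R,7S,9R)-12-acetoxy-15-(tert-butyldimethylsilyloxy)-4,5-epoxy-14-(4-methoxybenzyloxy)germacra-1(10),11(13)-dien-9-ol F5, a Mitsunobu esterification (PPh3, DIAD, isovaleric acid) inverts C9 and enters the route at 25.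

Step 12. The Still–Gennari olefination in the presence of a free carboxylate, with a bulky α-substituted phosphonate, may give low conversion. The fallback sets out from 16 and masks the acid: CDI then MeNHOMe·HCl gives (R)-3-(3-chloroprop-1-en-2-yl)-N-methoxy-N-methyl-5-oxopentanamide F1. The same olefination with 7 gives the Weinreb (Z)-enoate F2. Excess DIBAL-H at −78 °C reduces the ester to the alcohol and the amide to the aldehyde, giving the hydroxy aldehyde F3. Pinnick oxidation (NaClO2, NaH2PO4, 2-methyl-2-butene) then returns to the route at 18.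

Step 16. The one-pot half-reduction and epoxide closure may suffer from elimination of the tertiary iodide or over-reduction. The fallback sets out from 20 and reverses the order: K2CO3 in MeOH opens the lactone and the freed alkoxide closes the epoxide (the classical iodolactone-to-epoxy-ester conversion), giving the epoxy methyl ester F4. DIBAL-H (1.05 equiv, −78 °C) then reduces the ester to the aldehyde and returns at 22.

Further compounds
F1 | step 12 | (R)-3-(3-chloroprop-1-en-2-yl)-N-methoxy-N-methyl-5-oxopentanamide | O=CC[C@H](CC(=O)N(C)OC)C(=C)CCl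
F2 | step 12 | methyl (2Z,6E)-2-{(3R)-4-(chloromethyl)-3-[2-(methoxy(methyl)amino)-2-oxoethyl]pent-4-en-1-ylidene}-6-iodo-7-[(4-methoxybenzyl)oxy]hept-5-enoate (Weinreb (Z)-enoate) | CON(C)C(=O)C[C@@H](C/C=C(/CC/C=C(/I)COCc1ccc(OC)cc1)C(=O)OC)C(=C)CCl
F3 | step 12 | (3R,5Z,9E)-3-(3-chloroprop-1-en-2-yl)-6-(hydroxymethyl)-10-iodo-11-[(4-methoxybenzyl)oxy]undeca-5,9-dienal | O=CC[C@@H](C/C=C(/CC/C=C(/I)COCc1ccc(OC)cc1)CO)C(=C)CCl
F4 | step 16 | methyl (3R)-3-{[(2R,3S)-3-{[(tert-butyldimethylsilyl)oxy]methyl}-3-[(E)-4-iodo-5-[(4-methoxybenzyl)oxy]pent-3-en-1-yl]oxiran-2-yl]methyl}-4-(chloromethyl)pent-4-enoate | COC(=O)C[C@@H](C[C@H]1O[C@]1(CO[Si](C)(C)C(C)(C)C)CC/C=C(/I)COCc2ccc(OC)cc2)C(=C)CCl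
F5 | step 18 | (1(10)E,4S,5R,7S,9R)-12-acetoxy-15-(tert-butyldimethylsilyloxy)-4,5-epoxy-14-(4-methoxybenzyloxy)germacra-1(10),11(13)-dien-9-ol | C=C(COC(C)=O)[C@H]1C[C@@H](O)/C(COCc3ccc(OC)cc3)=C/CC[C@@]2(CO[Si](C)(C)C(C)(C)C)O[C@@H]2C1
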